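**Assumption:** the two cyclohexane descriptors in the SMILES are read as the cis-1,4-diol (both OH on one face, pyridone trans to the secondary OH). The side chain is (8R,10R), that is syn. Acidic enols are drawn in one tautomer.

## Retrosynthetic overview
- Militarinone A ⇒ aldol/dehydration (C2=C3) between a 3-acetyl-1,4-dihydroxy-2-pyridone core and a C13 (2E,4E,6R,8R)-dienal.
- Pyridone core ⇒ ring expansion of an N-acetoacetyl isoxazol-5(2H)-one. This makes C3–C4, and the ring oxygen stays on nitrogen as N–OH.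
- Isoxazolone ⇒ α-formyl ester + NH2OH. The α-formyl ester ⇒ formate + the methyl acetate aldol adduct of 4-hydroxycyclohexanone, which sets the cis-1,4-dioxygen pattern.
- Dienal ⇒ two Wittig homologations of (2R,4R)-2,4-dimethylhexanal ⇐ double asymmetric hydrogenation of the dienoate made from tiglic aldehyde.
- Ring order: cyclohexane (bought) → isoxazolone (step 3) → pyridone by expansion of that ring (step 4).

## Route

Step 1
Reactants: 1 4-hydroxycyclohexanone; 2 methyl acetate
Product: 6 methyl 2-[cis-1,4-bis(triethylsilyloxy)cyclohexyl]acetate, via silyloxy ketone 3 (not isolated), via lithium ester enolate 4 (not isolated), via lithium aldolate 5 (not isolated)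
Conditions: a) 1, Et3SiOTf (1.05 eq), 2,6-lutidine (1.1 eq), THF, −78 to 0 °C; b) cannulate into 2 + LiN(iPr)2 (2.2 eq each), THF, −78 °C; c) Et3SiOTf (1.3 eq), −78 to 0 °C
Reagents that add atoms: triethylsilyl trifluoromethanesulfonate, CC[Si](CC)(CC)OS(=O)(=O)C(F)(F)F
Why: Alcohol silylation followed by a Rathke-type ester-enolate aldol addition; the aggregated enolate attacks the chair with equatorial OSiEt3 from the equatorial side, so the new C–C bond is equatorial and the tertiary oxygen axial, cis to the C4 oxygen (about 3:1 expected, trans isomer removed by chromatography), and capping the aldolate in situ blocks retro-aldol.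

Step 2
Reactants: 6 methyl 2-[cis-1,4-bis(triethylsilyloxy)cyclohexyl]acetate
Product: 8 methyl 2-[cis-1,4-bis(triethylsilyloxy)cyclohexyl]-3-oxopropanoate, via lithium enolate 7 (not isolated)
Conditions: LiN(iPr)2 (1.1 eq), THF, −78 °C, 20 min; HCO2CH2CF3 (1.5 eq), −78 °C; AcOH (1.2 eq)
Reagents that add atoms: 2,2,2-trifluoroethyl formate, O=COCC(F)(F)F
Why: Crossed Claisen formylation of the kinetic ester enolate with a formate electrophilic enough to react at −78 °C, faster than β-elimination of silyloxide; the new α-carbon is a labile 1,3-dicarbonyl centre that becomes sp2 in step 3.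

Step 3
Reactants: 8 methyl 2-[cis-1,4-bis(triethylsilyloxy)cyclohexyl]-3-oxopropanoate
Product: 10 4-[cis-1,4-bis(triethylsilyloxy)cyclohexyl]isoxazol-5(2H)-one, via aldoxime 9 (not isolated)
Conditions: NH2OH (50 % aq, 1.2 eq), MeOH, 25 to 50 °C
Reagents that add atoms: hydroxylamine, NO
Why: Cyclocondensation of an α-formyl ester with hydroxylamine (oxime formation, then 5-exo-trig O-acylation with loss of methanol) is the standard entry to 4-substituted isoxazol-5(2H)-ones, and the near-neutral medium leaves both silyl ethers and the cis relationship untouched.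

Step 4
Reactants: 10 4-[cis-1,4-bis(triethylsilyloxy)cyclohexyl]isoxazol-5(2H)-one; 11 diketene
Product: 14 3-acetyl-5-[cis-1,4-bis(triethylsilyloxy)cyclohexyl]-1,4-dihydroxypyridin-2(1H)-one, via N-acetoacetyl isoxazolone 12 (not isolated), via ring-opened enamido ester 13 (not isolated)
Conditions: 11 (1.1 eq), Et3N (1.05 eq), THF, −20 to 0 °C; then NaOMe (2.5 eq) in MeOH, 0 to 25 °C; 1 M HCl to pH 4
Reagents that add atoms: none
Why: Proposed new method: the acidic N–H of 10 (pKa about 5) is acetoacetylated by diketene as sulfamate and imide anions are; in 12 the ring carbonyl is an O-acyl hydroxamate, an internal active ester; base first forms the β-ketoamide enolate, which shields the exocyclic amide from methanolysis; methoxide then relays the acyl group by opening the lactone to the (Z)-enamido ester 13 with the N–O bond intact; 6-exo-trig Dieckmann closure of the enolate carbon on that ester forges C3–C4, and loss of methoxide plus enolisation gives the aromatic pyridone dianion as an irreversible sink; the net result is an isomerisation 12→14 in which the five-membered N–O ring grows to six atoms by taking in the two-carbon unit while its oxygen remains on nitrogen as N–OH; the closest known reaction types are the Gabriel–Colman ring expansion of phthalimidoacetates and the Lacey–Dieckmann cyclisation of N-acetoacetyl amino esters, neither described for isoxazol-5-ones.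

Step 5
Reactants: 15 (E)-2-methylbut-2-enal
Product: 16 ethyl (2E,4E)-2,4-dimethylhexa-2,4-dienoate
Conditions: Ph3P=C(Me)CO2Et (1.2 eq), CH2Cl2, 40 °C
Reagents that add atoms: ethyl 2-(triphenylphosphoranylidene)propanoate, CCOC(=O)C(C)=P(c1ccccc1)(c1ccccc1)c1ccccc1
Why: Wittig olefination with a stabilised ylide gives the (E)-trisubstituted enoate (>95:5) and keeps the E geometry of the aldehyde.

Step 6
Reactants: 16 ethyl (2E,4E)-2,4-dimethylhexa-2,4-dienoate
Product: 17 ethyl (2R,4R)-2,4-dimethylhexanoate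
Conditions: [Ir(cod)(L)][B(C6H3(CF3)2)4] (1 mol %), H2 (50 bar), CH2Cl2, 25 °C; L = (R)-8-(di-tert-butylphosphinooxy)-2-phenyl-5,6,7,8-tetrahydroquinoline (the antipode of L is used if the first run, checked by optical rotation, gives ent-17)
Reagents that add atoms: none
Why: Iridium N,P-catalysed (Pfaltz-type) asymmetric hydrogenation of trisubstituted olefins; both E double bonds show the catalyst the same (chain)(Me)C=CH(chain) topology, so one ligand antipode adds H2 to the same topological face twice and sets C2 and C4 as the syn-(2R,4R) pair.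

Step 7
Reactants: 17 ethyl (2R,4R)-2,4-dimethylhexanoate
Product: 19 (2E,4R,6R)-2,4,6-trimethyloct-2-enal, via aldehyde 18 (not isolated)
Conditions: iBu2AlH (1.05 eq), toluene, −78 °C; then Ph3P=C(Me)CHO (1.5 eq), −78 to 90 °C; aq KNaC4H4O6
Reagents that add atoms: 2-(triphenylphosphoranylidene)propanal, CC(C=O)=P(c1ccccc1)(c1ccccc1)c1ccccc1
Why: Partial ester reduction to the aluminium hemiacetal and in situ Wittig olefination with a stabilised formyl ylide sets the (E)-C6=C7 bond, and the α-chiral aldehyde is never handled, which protects C8 from epimerisation.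

Step 8
Reactants: 19 (2E,4R,6R)-2,4,6-trimethyloct-2-enal
Product: 21 (2E,4E,6R,8R)-4,6,8-trimethyldeca-2,4-dienal, via dienyl dioxolane 20 (not isolated)
Conditions: (1,3-dioxolan-2-ylmethyl)triphenylphosphonium bromide (1.3 eq), KOtBu (1.25 eq), THF, 0 to 25 °C; then 1 M HCl, THF, 25 °C
Reagents that add atoms: (1,3-dioxolan-2-ylmethyl)triphenylphosphonium bromide, [Br-].C(C1OCCO1)[P+](c1ccccc1)(c1ccccc1)c1ccccc1; water, O
Why: Wittig two-carbon homologation with a masked formyl ylide cannot over-homologate, and the acidic acetal hydrolysis isomerises the E/Z mixture to the conjugated (2E)-dienal.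

Step 9
Reactants: 14 3-acetyl-5-[cis-1,4-bis(triethylsilyloxy)cyclohexyl]-1,4-dihydroxypyridin-2(1H)-one; 21 (2E,4E,6R,8R)-4,6,8-trimethyldeca-2,4-dienal
Product: 23 5-[cis-1,4-bis(triethylsilyloxy)cyclohexyl]-1,4-dihydroxy-3-[(4E,6E,8R,10R)-3-hydroxy-6,8,10-trimethyldodeca-4,6-dienoyl]pyridin-2(1H)-one (both C3 carbinol epimers), via trilithium salt 22 (not isolated)
Conditions: LiN(iPr)2 (3.1 eq), THF, −78 to −30 °C; 21 (1.1 eq), −78 °C; AcOH (3.2 eq)
Reagents that add atoms: none
Why: Polyanion aldol addition of a 3-acetyl-4-hydroxy heterocycle, where the last-formed acetyl enolate is the most nucleophilic site and adds 1,2 to the dienal at −78 °C; the new carbinol centre is erased in step 10, and the low temperature leaves C8 and C10 untouched.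

Step 10
Reactants: 23 5-[cis-1,4-bis(triethylsilyloxy)cyclohexyl]-1,4-dihydroxy-3-[(4E,6E,8R,10R)-3-hydroxy-6,8,10-trimethyldodeca-4,6-dienoyl]pyridin-2(1H)-one
Product: 25 militarinone A, via bis(triethylsilyl) ether 24 (not isolated)
Conditions: HF (48 % aq, 10 eq), MeCN, 0 to 25 °C
Reagents that add atoms: none
Why: Acid-promoted dehydration of a dienylic β-hydroxy ketone (ionisation to a pentadienyl cation, loss of the α-proton) gives the thermodynamic (2E)-trienone, and fluoride-mediated desilylation in the same medium frees both hydroxyl groups without touching any C–O stereocentre.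

## Compound list
1 | 4-hydroxycyclohexanone | O=C1CCC(O)CC1 | starting material
2 | methyl acetate | COC(C)=O | starting material
3 | 4-(triethylsilyloxy)cyclohexanone | O=C1CCC(O[Si](CC)(CC)CC)CC1 | intermediate
4 | lithium 1-methoxyethen-1-olate (enolate of 2) | [Li+].COC([O-])=C | intermediate
5 | lithium cis-1-(2-methoxy-2-oxoethyl)-4-(triethylsilyloxy)cyclohexan-1-olate (both oxygens on one face) | [Li+].COC(=O)C[C@]1([O-])CC[C@@H](O[Si](CC)(CC)CC)CC1 | intermediate
6 | methyl 2-[cis-1,4-bis(triethylsilyloxy)cyclohexyl]acetate | COC(=O)C[C@]1(O[Si](CC)(CC)CC)CC[C@@H](O[Si](CC)(CC)CC)CC1 | intermediate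
7 | lithium enolate of 6 | [Li+].COC([O-])=C[C@]1(O[Si](CC)(CC)CC)CC[C@@H](O[Si](CC)(CC)CC)CC1 | intermediate
8 | methyl 2-[cis-1,4-bis(triethylsilyloxy)cyclohexyl]-3-oxopropanoate (α-carbon labile, largely enol) | COC(=O)C(C=O)[C@]1(O[Si](CC)(CC)CC)CC[C@@H](O[Si](CC)(CC)CC)CC1 | intermediate
9 | methyl 2-[cis-1,4-bis(triethylsilyloxy)cyclohexyl]-3-(hydroxyimino)propanoate | COC(=O)C(C=NO)[C@]1(O[Si](CC)(CC)CC)CC[C@@H](O[Si](CC)(CC)CC)CC1 | intermediate
10 | 4-[cis-1,4-bis(triethylsilyloxy)cyclohexyl]isoxazol-5(2H)-one | O=C1ONC=C1[C@]2(O[Si](CC)(CC)CC)CC[C@@H](O[Si](CC)(CC)CC)CC2 | intermediate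
11 | diketene (4-methylideneoxetan-2-one) | C=C1CC(=O)O1 | starting material
12 | 2-(3-oxobutanoyl)-4-[cis-1,4-bis(triethylsilyloxy)cyclohexyl]isoxazol-5(2H)-one | CC(=O)CC(=O)N1OC(=O)C(=C1)[C@]2(O[Si](CC)(CC)CC)CC[C@@H](O[Si](CC)(CC)CC)CC2 | intermediate
13 | methyl (Z)-2-[cis-1,4-bis(triethylsilyloxy)cyclohexyl]-3-[hydroxy(3-oxobutanoyl)amino]prop-2-enoate (sodium salt in the flask, drawn neutral) | COC(=O)/C(=C\N(O)C(=O)CC(C)=O)[C@]1(O[Si](CC)(CC)CC)CC[C@@H](O[Si](CC)(CC)CC)CC1 | intermediate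
14 | 3-acetyl-5-[cis-1,4-bis(triethylsilyloxy)cyclohexyl]-1,4-dihydroxypyridin-2(1H)-one | CC(=O)c1c(O)c([C@]2(O[Si](CC)(CC)CC)CC[C@@H](O[Si](CC)(CC)CC)CC2)cn(O)c1=O | intermediate
15 | (E)-2-methylbut-2-enal (tiglic aldehyde) | C/C=C(\C)C=O | starting material
16 | ethyl (2E,4E)-2,4-dimethylhexa-2,4-dienoate | C/C=C(C)/C=C(\C)C(=O)OCC | intermediate
17 | ethyl (2R,4R)-2,4-dimethylhexanoate | CC[C@@H](C)C[C@@H](C)C(=O)OCC | intermediate
18 | (2R,4R)-2,4-dimethylhexanal | CC[C@@H](C)C[C@@H](C)C=O | intermediate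
19 | (2E,4R,6R)-2,4,6-trimethyloct-2-enal | CC[C@@H](C)C[C@@H](C)/C=C(C)/C=O | intermediate
20 | 2-[(3E,5R,7R)-3,5,7-trimethylnona-1,3-dien-1-yl]-1,3-dioxolane (C1=C2 E/Z mixture) | CC[C@@H](C)C[C@@H](C)/C=C(C)/C=CC1OCCO1 | intermediate
21 | (2E,4E,6R,8R)-4,6,8-trimethyldeca-2,4-dienal | CC[C@@H](C)C[C@@H](C)/C=C(C)/C=C/C=O | intermediate
22 | trilithium salt of 14 (N-oxide, 4-oxide, acetyl enolate) | [Li+].[Li+].[Li+].C=C([O-])c1c([O-])c([C@]2(O[Si](CC)(CC)CC)CC[C@@H](O[Si](CC)(CC)CC)CC2)cn([O-])c1=O | intermediate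
23 | 5-[cis-1,4-bis(triethylsilyloxy)cyclohexyl]-1,4-dihydroxy-3-[(4E,6E,8R,10R)-3-hydroxy-6,8,10-trimethyldodeca-4,6-dienoyl]pyridin-2(1H)-one (carbinol epimers) | CC[C@@H](C)C[C@@H](C)/C=C(C)/C=C/C(O)CC(=O)c1c(O)c([C@]2(O[Si](CC)(CC)CC)CC[C@@H](O[Si](CC)(CC)CC)CC2)cn(O)c1=O | intermediate
24 | militarinone A bis(triethylsilyl) ether | CC[C@@H](C)C[C@@H](C)/C=C(C)/C=C/C=C/C(=O)c1c(O)c([C@]2(O[Si](CC)(CC)CC)CC[C@@H](O[Si](CC)(CC)CC)CC2)cn(O)c1=O | intermediate
25 | militarinone A, 5-(cis-1,4-dihydroxycyclohexyl)-1,4-dihydroxy-3-[(2E,4E,6E,8R,10R)-6,8,10-trimethyldodeca-2,4,6-trienoyl]pyridin-2(1H)-one | CC[C@@H](C)C[C@@H](C)/C=C(C)/C=C/C=C/C(=O)c1c(O)c([C@]2(O)CC[C@@H](O)CC2)cn(O)c1=O | target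

## Step count and risks
Total steps: 10. Longest linear sequence: 6 (steps 1–4, 9, 10). The side-chain arm (steps 5–8, 9, 10) is equally long.

**Step 4, the new ring expansion.**
- Possible failures are O- instead of N-acylation, methanolysis of the N-acyl group, or base-induced cleavage of the 3-unsubstituted ring.
- The fallback uses known chemistry. It sets out from 8 and comes back at 14.
- Condense 8 with O-benzylhydroxylamine (BnONH2·HCl, NaOAc, MeOH) to methyl 3-(benzyloxyamino)-2-[cis-1,4-bis(triethylsilyloxy)cyclohexyl]prop-2-enoate F1.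
- Acylate its nitrogen with acetylketene (2,2,6-trimethyl-1,3-dioxin-4-one, toluene, 110 °C) to methyl 3-[benzyloxy(3-oxobutanoyl)amino]-2-[cis-1,4-bis(triethylsilyloxy)cyclohexyl]prop-2-enoate F2.
- Close the ring by Lacey–Dieckmann cyclisation (NaOMe, MeOH) to 3-acetyl-1-(benzyloxy)-5-[cis-1,4-bis(triethylsilyloxy)cyclohexyl]-4-hydroxypyridin-2(1H)-one F3.
- Hydrogenolyse the O-benzyl group (H2, Pd/C, EtOAc) to 14. This costs three extra steps.

**Step 9, the trianion aldol.**
- Possible failures are incomplete third deprotonation, proton transfer from the dienal, and a capricious dehydration in step 10.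
- The fallback replaces aldol/dehydration by a Horner–Wadsworth–Emmons olefination. It sets out from 10 and 21 and comes back at 24.
- Heat 10 with diethyl [(2,2-dimethyl-4-oxo-1,3-dioxin-6-yl)methyl]phosphonate (toluene, 110 °C) to diethyl {4-[4-(cis-1,4-bis(triethylsilyloxy)cyclohexyl)-5-oxoisoxazol-2(5H)-yl]-2,4-dioxobutyl}phosphonate F4.
- Expand the ring as in step 4 (NaOMe, MeOH) to diethyl {2-[5-(cis-1,4-bis(triethylsilyloxy)cyclohexyl)-1,4-dihydroxy-2-oxo-1,2-dihydropyridin-3-yl]-2-oxoethyl}phosphonate F5.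
- Olefinate 21 with its trianion (KOtBu, 3.2 eq, THF, 0 °C) to 24 with the (2E) bond in place. Step 10 then only has to remove the silyl groups.

**Step 2, formylation of a β-silyloxy ester enolate.**
- The expected failure is β-elimination to the cyclohexylidene acetate.
- The fallback avoids a free enolate. It sets out from 6 and comes back at 10.
- Deprotonate 6 with LiN(iPr)2 in the presence of Me3SiCl (in situ quench, THF, −78 °C) to the ketene silyl acetal [2-(cis-1,4-bis(triethylsilyloxy)cyclohexyl)-1-methoxyethenyloxy]trimethylsilane F6.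
- Carry out a Mukaiyama-type alkylation with HC(OMe)3 and BF3·OEt2 (CH2Cl2, −78 °C) to methyl 2-[cis-1,4-bis(triethylsilyloxy)cyclohexyl]-3,3-dimethoxypropanoate F7.
- Treat F7 with NH2OH·HCl and NaOAc in aqueous MeOH at 50 °C. This unmasks the aldehyde, forms the oxime and cyclises to 10.

## Further compounds
F1 | step 4 | methyl 3-(benzyloxyamino)-2-[cis-1,4-bis(triethylsilyloxy)cyclohexyl]prop-2-enoate | COC(=O)C(=CNOCc1ccccc1)[C@]2(O[Si](CC)(CC)CC)CC[C@@H](O[Si](CC)(CC)CC)CC2
F2 | step 4 | methyl 3-[benzyloxy(3-oxobutanoyl)amino]-2-[cis-1,4-bis(triethylsilyloxy)cyclohexyl]prop-2-enoate | COC(=O)C(=CN(OCc1ccccc1)C(=O)CC(C)=O)[C@]2(O[Si](CC)(CC)CC)CC[C@@H](O[Si](CC)(CC)CC)CC2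
F3 | step 4 | 3-acetyl-1-(benzyloxy)-5-[cis-1,4-bis(triethylsilyloxy)cyclohexyl]-4-hydroxypyridin-2(1H)-one | CC(=O)c1c(O)c([C@]2(O[Si](CC)(CC)CC)CC[C@@H](O[Si](CC)(CC)CC)CC2)cn(OCc3ccccc3)c1=O
F4 | step 9 | diethyl {4-[4-(cis-1,4-bis(triethylsilyloxy)cyclohexyl)-5-oxoisoxazol-2(5H)-yl]-2,4-dioxobutyl}phosphonate | CCOP(=O)(OCC)CC(=O)CC(=O)N1OC(=O)C(=C1)[C@]2(O[Si](CC)(CC)CC)CC[C@@H](O[Si](CC)(CC)CC)CC2
F5 | step 9 | diethyl {2-[5-(cis-1,4-bis(triethylsilyloxy)cyclohexyl)-1,4-dihydroxy-2-oxo-1,2-dihydropyridin-3-yl]-2-oxoethyl}phosphonate | CCOP(=O)(OCC)CC(=O)c1c(O)c([C@]2(O[Si](CC)(CC)CC)CC[C@@H](O[Si](CC)(CC)CC)CC2)cn(O)c1=O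
F6 | step 2 | [2-(cis-1,4-bis(triethylsilyloxy)cyclohexyl)-1-methoxyethenyloxy]trimethylsilane | COC(O[Si](C)(C)C)=C[C@]1(O[Si](CC)(CC)CC)CC[C@@H](O[Si](CC)(CC)CC)CC1
F7 | step 2 | methyl 2-[cis-1,4-bis(triethylsilyloxy)cyclohexyl]-3,3-dimethoxypropanoate | COC(OC)C(C(=O)OC)[C@]1(O[Si](CC)(CC)CC)CC[C@@H](O[Si](CC)(CC)CC)CC1
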